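The readings stem from a simulated flask from invented constants; scatter was added.

| flask | starting complex | incoming ligand | remark | time |
|---|---|---|---|---|
| teal | 1.5 M | 1.5 M | run made earlier |  |
| flask | 3.0 M | 1.50 M |  | 2.5 min |

teal run (percent of the starting complex charged)

| time / min | complex with two exchanged / % | starting complex / % |
|---|---|---|
| 0.500 | 13.7 | 46.3 |
| 1.00 | 9.5 | 46.5 |
| 1.50 | 7.9 | 46.7 |
| 2.00 | 6.9 | 46.3 |
| 2.50 | 6.7 | 46.7 |
| 3.00 | 6.7 | 46.6 |

(standard deviation of a reading: 0.3 percentage points)

- the numbers in the tables scatter by 0.3 percentage points (one standard deviation)

1. equivalents of incoming ligand to starting complex, everything else as given, that leave most complex with two exchanged at 2.5 min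
2. the amount of complex with two exchanged then, in percent of the starting complex charged
3. the amount of complex with two exchanged with the amounts as given

In a one-step world every starting complex that reacts ends as complex with two exchanged, and the teal run would hold 53.3% of it. It holds 6.7% at 2.50 min, down from 13.7% at 0.500 min and still 6.7% at 3.00 min. Starting complex reads 46.3% at the first reading and 46.6% at the last, so it had stopped falling by the first reading, and you read incoming ligand as the limiting reagent.

So decide the next charge by following one ligand molecule, not one complex. Its yield per ligand, the moles of complex with two exchanged standing at 2.5 min per mole of ligand charged, reads 6.70% in the teal run, with the scatter of its readings. The flask holds 3.0 M of starting complex where teal held 1.5 M, so the forks may shift, but you assume they do not. Then 1.50 M of ligand gives 3.35% of the starting complex charged. Teal, at one equivalent, holds 6.70% with starting complex to spare, so you would not run at 0.5 equivalents: charge at least one equivalent of ligand. Teal has no reading above that, so your reckoning names no best charge.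

The forecast, reasoning that “each reacted complex took about two ligands”, gave 3% as charged, less than your figure, and 14% at 2 equiv.

    starting complex + incoming ligand → leaving ligand + complex with one exchanged (k = 0.120 /M/s)
    complex with one exchanged → side product (k = 0.0580 /s)
    complex with two exchanged ⇌ isomer of the product (K = 2.70, k = 0.0240 /s)
    complex with one exchanged + incoming ligand → leaving ligand + complex with two exchanged (k = 0.510 /M/s)
    complex with two exchanged + incoming ligand → leaving ligand + complex with three exchanged (k = 0.150 /M/s)

The flask gives 3.59% as charged, a yield of 7.18% per ligand, and its best charge is 1.58 equiv, giving 8.32%. By 0.250 min the exchanges had brought incoming ligand down to 0.102% of its charge, with starting complex at 68.1% and complex with two exchanged at 9.78%. In the flask incoming ligand stood at 0% at 1.25 min. Complex with two exchanged passed into isomer of the product, reaching 3.59% beside 9.43% at 2.50 min, while complex with one exchanged went to side product, 16.3%. With 2.5 M of ligand, the yield per ligand from teal gives 5.58%, and that neighbour flask holds 6.02%.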